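**One step.** In a one-step world of first order, starting material turns to target at a fixed fraction per second, so the share turned at a given time is the same at every charge. The bench rule follows: read the share at that time from one run and multiply by the new charge, the time and temperature held the same.

| flask | starting material | time |
|---|---|---|
| blue | 0.0800 M |  |
| red | 0.0320 M |  |
| ochre | 0.160 M |  |
| grey | 0.400 M | 190 s |

- blue run (time / s: [target] / M): 7.6: 0.00387; 17: 0.00850; 38: 0.01768; 85: 0.03353; 190: 0.04957
- red run (time / s: [target] / M): 7.6: 0.00181; 17: 0.00443; 38: 0.00953; 85: 0.01692; 190: 0.02214
- ochre run (time / s: [target] / M): 7.6: 0.00621; 17: 0.01268; 38: 0.02779; 85: 0.05413; 190: 0.08653

(readings scatter by 2 × 10⁻⁴ M)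

1. order of the initial rate in [starting material], near the charge of the blue run, the rate being that where two percent of its starting material are target (one fixed amount of target, the same in the runs compared)
2. target in the grey run at 190 s, as a share of the starting material charged

- Overall: starting material -> target.
- Constant volume, constant temperature.
- What is held in complexes is read along with the free species.
- An order is taken over about fifteen percent of the charge, up and down.

**The border.** At 190 s the blue run holds 62.0% of its charge as target, so the rule promises that share for the grey run. But the red run holds 69.2% and the ochre run 54.1%. The ochre share over the red share is 0.782, where the rule needs 1. The scatter is 0.903% of the red reading, so that gap is far wider than the scatter.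

**Charge order.** So we measure the failure. At one time, divide the logarithm of the ratio of target in two runs by the logarithm of the ratio of their charges, and call this the charge order n, an apparent order. At 190 s, n is 0.880 from red to blue and 0.804 from blue to ochre.

**Our reckoning.** The midpoints of the steps red to blue, blue to ochre and ochre to grey lie evenly on a logarithmic scale, so we continue the drop and take 0.728 from ochre to grey. Scaling the ochre reading by that order gives 42.1% for the grey run. At the reading of 17 s, n from red to ochre reads 0.653. We commit to this as the initial order, though it is a stand-in, since the ochre run then holds more target than the red run.

The forecast gave 0.67 (0.58 to 0.76) and 35% (31% to 39%), a grey value lower than ours, and said: “The main uncertainty is extrapolating beyond the tested concentrations”.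

**The result.** The grey run gives 41.4% of its charge as target, from these steps:

    starting material → target (0.01720 /s)
    2 starting material → side product (0.02620 /M/s)
    target → decomposed product (0.002110 /s)
    2 starting material ⇌ idle substrate dimer, settled at all times (25.30 /M)

From ochre to grey, n is therefore 0.708, lower than the 0.804 from blue to ochre. Where target equals 2 percent of the blue charge, the red run makes it at 2.8 × 10⁻⁴ M/s and the ochre run at 8.0 × 10⁻⁴ M/s, so the same logarithmic ratio, taken on these rates instead of on target, is 0.653 from red to ochre. The order asked, near the blue charge, is 0.64.

The earlier runs and the new flask are calculated from invented constants, noise included.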